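The succinimide ring (C13–C14–C15–N–C16, labdane numbering) is opened at C14–C15: C13–C14 is read as the reduced form of an acrylamide C=CH2 and C15 as a formyl carbon on the imide nitrogen, so the ring hides a 2-aza-3-oxopent-4-enal. Rhodium-catalysed intramolecular hydroacylation of this N-formyl acrylamide should forge C14–C15, close the ring and set C13 in one redox-neutral isomerisation. The C12 carbinol flanking C13 makes the precursor a Morita–Baylis–Hillman adduct of a C12 aldehyde, reached from (+)-sclareolide, which supplies C5, C9 and C10 and relays C2 (C–H chlorination) and C7 (ketone reduction).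

Key step: step 11

Remark on the chemistry: labdane numbering is used (C1–C10 decalin, C11–C16 side chain, C17 exocyclic methylene). The N-chloroamide of step 1 and the catalyst α-isocupreine of step 8 are taken as reagents, each one step from N-tert-butyl-3,5-bis(trifluoromethyl)benzamide (N-chlorination) and quinine (acid-mediated cyclisation with O-demethylation).

Step 1
Reactants: 1 (+)-sclareolide
Product: 2 2α-chlorosclareolide
Conditions: N-chloro-N-tert-butyl-3,5-bis(trifluoromethyl)benzamide, Cs2CO3, PhH, visible light, 55 °C
Reagents that add atoms: N-chloro-N-tert-butyl-3,5-bis(trifluoromethyl)benzamide, CC(C)(C)N(Cl)C(=O)c1cc(C(F)(F)F)cc(C(F)(F)F)c1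
Why: Radical-chain C–H chlorination: the bulky, electrophilic amidyl radical should abstract hydrogen at C2, the one ring methylene that is neither next to a quaternary carbon nor deactivated by the lactone, and chlorine transfer to the C2 radical from the face opposite the axial C4 and C10 methyl groups gives the equatorial 2α-chloride.

Step 2
Reactants: 2 2α-chlorosclareolide
Product: 3 8α-hydroxy Weinreb amide
Conditions: MeNH(OMe)·HCl, AlMe3, CH2Cl2, 0 °C to rt
Reagents that add atoms: N,O-dimethylhydroxylamine hydrochloride, CNOC.Cl
Why: Weinreb aminolysis of the γ-lactone by the aluminium amide made in the flask; attack is at the acyl carbon C12, so the C8–O bond and every stereocentre stay untouched and C8 becomes a free equatorial tertiary alcohol.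

Step 3
Reactants: 3 8α-hydroxy Weinreb amide
Product: 4 8(17)-ene Weinreb amide
Conditions: SOCl2, pyridine, CH2Cl2, −78 °C
Reagents that add atoms: none
Why: Base-mediated dehydration (E2) of the activated tertiary alcohol: the equatorial 8α-oxygen has no antiperiplanar ring hydrogen, so elimination should take a hydrogen of the axial C17 methyl group and give the exocyclic 8(17)-alkene.

Step 4
Reactants: 4 8(17)-ene Weinreb amide
Product: 6 8(17)-en-7-one Weinreb amide, via 7α-alcohol 5 (not isolated)
Conditions: SeO2 (cat.), t-BuOOH, CH2Cl2, rt; then Dess–Martin periodinane, same pot, rt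
Reagents that add atoms: tert-butyl hydroperoxide, CC(C)(C)OO
Why: Riley allylic oxidation (ene reaction then 2,3-sigmatropic shift) hydroxylates the ring methylene C7 next to the exocyclic alkene in preference to the methine C9, and Dess–Martin oxidation of the crude axial alcohol gives the enone, so the C7 configuration formed first does not matter.

Step 5
Reactants: 6 8(17)-en-7-one Weinreb amide
Product: 7 7β-alcohol
Conditions: NaBH4, CeCl3·7H2O, MeOH, −78 to 0 °C
Reagents that add atoms: none
Why: Luche 1,2-reduction: the small hydride should attack C7 along the axial trajectory on the α face, which gives the equatorial 7β-alcohol, while CeCl3 suppresses conjugate reduction and the Weinreb amide is inert to NaBH4.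

Step 6
Reactants: 7 7β-alcohol
Product: 8 7β-acetate
Conditions: Ac2O, pyridine, DMAP (cat.), CH2Cl2, rt
Reagents that add atoms: acetic anhydride, CC(=O)OC(C)=O
Why: DMAP-catalysed acylation of the unhindered equatorial allylic alcohol; no stereocentre is involved.

Step 7
Reactants: 8 7β-acetate
Product: 9 C12 aldehyde
Conditions: Cp2Zr(H)Cl, THF, rt, short reaction time
Reagents that add atoms: none
Why: Reduction of the Weinreb amide with Cp2Zr(H)Cl (hydrozirconation of the amide C=O) stops at the aldehyde oxidation level because the aldehyde is released only on work-up, and the reagent leaves the acetate, the alkyl chloride and, at short reaction time, the hindered 1,1-disubstituted alkene alone.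

Step 8
Reactants: 9 C12 aldehyde; 10 1,1,1,3,3,3-hexafluoropropan-2-yl acrylate
Product: 11 (12S) Morita–Baylis–Hillman adduct
Conditions: α-isocupreine (10 mol %), DMF, −55 °C
Reagents that add atoms: none
Why: Amine-catalysed asymmetric Morita–Baylis–Hillman reaction: the quinuclidine nitrogen of the catalyst adds to the activated acrylate, the resulting enolate attacks the aldehyde and the catalyst phenol steers the proton transfer, so this catalyst (enantiocomplementary to β-isocupreidine) should set (12S) under catalyst control with little influence from the remote C9 centre.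

Step 9
Reactants: 11 (12S) Morita–Baylis–Hillman adduct
Product: 12 12-O-triethylsilyl ether
Conditions: Et3SiOTf, 2,6-lutidine, CH2Cl2, −78 °C
Reagents that add atoms: triethylsilyl trifluoromethanesulfonate, CC[Si](CC)(CC)OS(=O)(=O)C(F)(F)F
Why: Silylation of the secondary allylic alcohol with a silyl triflate and a hindered pyridine base at low temperature, which leaves the activated ester intact and blocks the N-to-O formyl transfer that a free C12 hydroxyl would cause after step 10.

Step 10
Reactants: 12 12-O-triethylsilyl ether; 13 formamide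
Product: 14 N-formyl acrylamide
Conditions: KN(SiMe3)2, THF, −40 to 0 °C; AcOH quench
Reagents that add atoms: none
Why: N-Acylation of an amide anion by an activated ester (acyclic imide synthesis): potassium formamide, made in the flask, should attack the hexafluoroisopropyl ester at the acyl carbon, and the N-formyl amide is deprotonated at once by the second equivalent, which shields it from further attack until the acidic quench.

Step 11
Reactants: 14 N-formyl acrylamide
Product: 16 haterumaimide N, via triethylsilyl ether 15 (not isolated)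
Conditions: [Rh(nbd)((R)-BINAP)]BF4 (5 mol %, pre-activated with H2), CH2Cl2, 25 °C; then HF·pyridine, THF, 0 °C
Reagents that add atoms: none
Why: Proposed new method: cationic monovalent rhodium should add oxidatively into the formyl C15–H bond, which the second acyl group on nitrogen makes aldehyde-like, to give a carbamoyl hydride of trivalent rhodium that binds the C13=C14 alkene (the C16=O oxygen can chelate and retard decarbonylation); hydride migration to C13 puts rhodium on C14 in a six-membered rhodacycle, C14–C15 reductive elimination releases the succinimide, and fluoride then removes the silyl ether. The closest known reactions are the rhodium-bisphosphine hydroacylation of 4-substituted pent-4-enals to 3-substituted cyclopentanones and the ruthenium-carbonyl hydrocarbamoylation of N-allylformamides to pyrrolidin-2-ones; neither has been shown on N-formyl acrylamides. The succinimide ring closes in a formal 5-endo-trig sense at C14, which is feasible because the bond forms by reductive elimination from the metallacycle and not by direct attack on the alkene. The new stereocentre C13 is set in the hydride-insertion step by the chiral pocket of (R)-BINAP, which differentiates the faces of the 1,1-disubstituted alkene as in the pentenal series, with the C12 silyloxy centre as a secondary element. The step needs anti-Markovnikov insertion, secured by ring size because the Markovnikov mode leads only to a strained four-membered malonimide and is reversible, and it needs chemoselectivity for the acrylamide over the remote, hindered C8=C17 alkene, secured by intramolecularity.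

Compound list

1 | (+)-sclareolide, (3aR,5aS,9aS,9bR)-3a,6,6,9a-tetramethyldecahydronaphtho[2,1-b]furan-2(1H)-one (13,14,15,16-tetranorlabdan-12,8α-olide) | C[C@@]12CC[C@H]3C(C)(C)CCC[C@]3(C)[C@H]1CC(=O)O2 | starting material
2 | 2α-chlorosclareolide (equatorial chloride at C2 of ring A) | C[C@@]12CC[C@H]3C(C)(C)C[C@H](Cl)C[C@]3(C)[C@H]1CC(=O)O2 | intermediate
3 | 2α-chloro-8α-hydroxy-N-methoxy-N-methyl-13,14,15,16-tetranorlabdan-12-amide | C[C@@]1(O)CC[C@H]2C(C)(C)C[C@H](Cl)C[C@]2(C)[C@H]1CC(=O)N(C)OC | intermediate
4 | 2α-chloro-N-methoxy-N-methyl-13,14,15,16-tetranorlabd-8(17)-en-12-amide | C=C1CC[C@H]2C(C)(C)C[C@H](Cl)C[C@]2(C)[C@H]1CC(=O)N(C)OC | intermediate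
5 | 2α-chloro-7α-hydroxy-N-methoxy-N-methyl-13,14,15,16-tetranorlabd-8(17)-en-12-amide (axial allylic alcohol) | C=C1[C@H](O)C[C@H]2C(C)(C)C[C@H](Cl)C[C@]2(C)[C@H]1CC(=O)N(C)OC | intermediate (not isolated)
6 | 2α-chloro-N-methoxy-N-methyl-7-oxo-13,14,15,16-tetranorlabd-8(17)-en-12-amide | C=C1C(=O)C[C@H]2C(C)(C)C[C@H](Cl)C[C@]2(C)[C@H]1CC(=O)N(C)OC | intermediate
7 | 2α-chloro-7β-hydroxy-N-methoxy-N-methyl-13,14,15,16-tetranorlabd-8(17)-en-12-amide (equatorial alcohol) | C=C1[C@@H](O)C[C@H]2C(C)(C)C[C@H](Cl)C[C@]2(C)[C@H]1CC(=O)N(C)OC | intermediate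
8 | 7β-acetoxy-2α-chloro-N-methoxy-N-methyl-13,14,15,16-tetranorlabd-8(17)-en-12-amide | C=C1[C@@H](OC(C)=O)C[C@H]2C(C)(C)C[C@H](Cl)C[C@]2(C)[C@H]1CC(=O)N(C)OC | intermediate
9 | 7β-acetoxy-2α-chloro-13,14,15,16-tetranorlabd-8(17)-en-12-al | C=C1[C@@H](OC(C)=O)C[C@H]2C(C)(C)C[C@H](Cl)C[C@]2(C)[C@H]1CC=O | intermediate
10 | 1,1,1,3,3,3-hexafluoropropan-2-yl acrylate | C=CC(=O)OC(C(F)(F)F)C(F)(F)F | starting material
11 | 1,1,1,3,3,3-hexafluoropropan-2-yl (12S)-7β-acetoxy-2α-chloro-12-hydroxy-15-norlabda-8(17),13(14)-dien-16-oate (2-substituted acrylate) | C=C1[C@@H](OC(C)=O)C[C@H]2C(C)(C)C[C@H](Cl)C[C@]2(C)[C@H]1C[C@H](O)C(=C)C(=O)OC(C(F)(F)F)C(F)(F)F | intermediate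
12 | 1,1,1,3,3,3-hexafluoropropan-2-yl (12S)-7β-acetoxy-2α-chloro-12-(triethylsilyloxy)-15-norlabda-8(17),13(14)-dien-16-oate | C=C1[C@@H](OC(C)=O)C[C@H]2C(C)(C)C[C@H](Cl)C[C@]2(C)[C@H]1C[C@H](O[Si](CC)(CC)CC)C(=C)C(=O)OC(C(F)(F)F)C(F)(F)F | intermediate
13 | formamide | NC=O | starting material
14 | (12S)-7β-acetoxy-2α-chloro-N-formyl-12-(triethylsilyloxy)-15-norlabda-8(17),13(14)-dien-16-amide (the formyl carbon becomes C15) | C=C1[C@@H](OC(C)=O)C[C@H]2C(C)(C)C[C@H](Cl)C[C@]2(C)[C@H]1C[C@H](O[Si](CC)(CC)CC)C(=C)C(=O)NC=O | intermediate
15 | (12S,13R)-7β-acetoxy-2α-chloro-12-(triethylsilyloxy)labd-8(17)-ene-15,16-dioic imide (3-substituted pyrrolidine-2,5-dione) | C=C1[C@@H](OC(C)=O)C[C@H]2C(C)(C)C[C@H](Cl)C[C@]2(C)[C@H]1C[C@H](O[Si](CC)(CC)CC)[C@H]1CC(=O)NC1=O | intermediate (not isolated)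
16 | haterumaimide N, (12S,13R)-7β-acetoxy-2α-chloro-12-hydroxylabd-8(17)-ene-15,16-dioic imide | C=C1[C@@H](OC(C)=O)C[C@H]2C(C)(C)C[C@H](Cl)C[C@]2(C)[C@H]1C[C@H](O)[C@H]1CC(=O)NC1=O | target

Total step count: 11. Longest linear sequence: 11 steps (1 to 16; the route is fully linear).

Steps most likely to fail

1. Step 11 (bears the label "Proposed new method:"). Three things may go wrong. The carbamoyl rhodium hydride may lose CO, which removes the formyl group and deactivates the catalyst as a carbonyl complex. Markovnikov insertion followed by β-hydride elimination may isomerise the allylic silyl ether. The hydride may be delivered to the wrong face of C13 if the ligand and the C12 centre are mismatched; which BINAP antipode is matched cannot be deduced for this new substrate class. Fallback with known chemistry, setting out from aldehyde 9 and coming back at 16: an Evans syn-aldol reaction of 9 with the dibutylboron enolate of (R)-4-benzyl-3-(3-cyanopropanoyl)oxazolidin-2-one (Bu2BOTf, i-Pr2NEt, CH2Cl2, −78 to 0 °C) should give, through the chair transition state of the Z-enolate, the (12S,13R) cyanomethyl aldol adduct F1. Neutral hydration of the nitrile with [PtH(PMe2OH)(PMe2O)2H] in aqueous EtOH at 80 °C should give the primary amide F2. Its nitrogen then attacks the acyl carbon C16 (5-exo-trig, catalytic Et3N if needed) and expels the oxazolidinone, which gives 16 directly; here the ring is closed at N–C16 and both side-chain stereocentres come from the auxiliary.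

2. Step 8. What may go wrong: slow addition to the β-branched, enolisable aldehyde, consumption of the adduct by acetal formation with a second aldehyde molecule, and incomplete catalyst control over the C12 configuration. Fallback, setting out from aldehyde 9 and coming back at 14: an Evans syn-aldol reaction of 9 with the dibutylboron enolate of (R)-4-benzyl-3-[3-(phenylselanyl)propanoyl]oxazolidin-2-one should give the selenide aldol adduct F3, in which the auxiliary fixes (12S). Silylation (Et3SiOTf, 2,6-lutidine) gives the triethylsilyl ether F4. Oxidation at selenium with NaIO4 in aqueous THF/MeOH gives the selenoxide F5, which undergoes syn-elimination across C13–C14 at rt to the α-methylene N-acyl oxazolidinone F6 (the auxiliary-derived C13 centre is erased on purpose). Potassium formamide then displaces the oxazolidinone at C16 under the conditions of step 10 and the route is rejoined at 14.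

3. Step 10. What may go wrong: conjugate addition of the formamide anion to the activated acrylate in competition with acyl substitution, and loss of the formyl group from the product during quench or chromatography. Fallback, setting out from 12 and coming back at 14: ammonolysis of the activated ester (NH3 in dioxane, 0 °C) gives the primary acrylamide F7. Condensation with N,N-dimethylformamide dimethyl acetal (CH2Cl2, rt) gives the N-acylformamidine F8. Brief hydrolysis of the amidine C=N bond in buffered aqueous acetic acid at 0 °C releases dimethylamine and gives the N-formyl amide 14 without basic conditions.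

Further compounds

F1 | step 11 | (R)-4-benzyl-3-acyl-oxazolidin-2-one syn-aldol adduct of 9, (12S,13R), with a cyanomethyl group (C14–C15≡N) on C13 | C=C1[C@@H](OC(C)=O)C[C@H]2C(C)(C)C[C@H](Cl)C[C@]2(C)[C@H]1C[C@H](O)[C@@H](CC#N)C(=O)N1[C@H](Cc2ccccc2)COC1=O
F2 | step 11 | primary amide from hydration of F1 (C15 carboxamide, acyl oxazolidinone at C16) | C=C1[C@@H](OC(C)=O)C[C@H]2C(C)(C)C[C@H](Cl)C[C@]2(C)[C@H]1C[C@H](O)[C@@H](CC(N)=O)C(=O)N1[C@H](Cc2ccccc2)COC1=O
F3 | step 8 | (R)-4-benzyl-3-acyl-oxazolidin-2-one syn-aldol adduct of 9, (12S), with a phenylselanylmethyl group on C13 | C=C1[C@@H](OC(C)=O)C[C@H]2C(C)(C)C[C@H](Cl)C[C@]2(C)[C@H]1C[C@H](O)[C@@H](C[Se]c1ccccc1)C(=O)N1[C@H](Cc2ccccc2)COC1=O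
F4 | step 8 | 12-O-triethylsilyl ether of F3 | C=C1[C@@H](OC(C)=O)C[C@H]2C(C)(C)C[C@H](Cl)C[C@]2(C)[C@H]1C[C@H](O[Si](CC)(CC)CC)[C@@H](C[Se]c1ccccc1)C(=O)N1[C@H](Cc2ccccc2)COC1=O
F5 | step 8 | selenoxide of F4 | C=C1[C@@H](OC(C)=O)C[C@H]2C(C)(C)C[C@H](Cl)C[C@]2(C)[C@H]1C[C@H](O[Si](CC)(CC)CC)[C@@H](C[Se](=O)c1ccccc1)C(=O)N1[C@H](Cc2ccccc2)COC1=O
F6 | step 8 | (12S) α-methylene N-acyl (R)-4-benzyloxazolidin-2-one with 12-O-triethylsilyl ether | C=C1[C@@H](OC(C)=O)C[C@H]2C(C)(C)C[C@H](Cl)C[C@]2(C)[C@H]1C[C@H](O[Si](CC)(CC)CC)C(=C)C(=O)N1[C@H](Cc2ccccc2)COC1=O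
F7 | step 10 | (12S)-7β-acetoxy-2α-chloro-12-(triethylsilyloxy)-15-norlabda-8(17),13(14)-dien-16-amide (primary acrylamide) | C=C1[C@@H](OC(C)=O)C[C@H]2C(C)(C)C[C@H](Cl)C[C@]2(C)[C@H]1C[C@H](O[Si](CC)(CC)CC)C(=C)C(N)=O
F8 | step 10 | N-[(dimethylamino)methylidene] derivative of F7 (N-acylformamidine) | C=C1[C@@H](OC(C)=O)C[C@H]2C(C)(C)C[C@H](Cl)C[C@]2(C)[C@H]1C[C@H](O[Si](CC)(CC)CC)C(=C)C(=O)N=CN(C)C
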